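**Plan**
- Numbering: ring A atoms keep their flavone numbers throughout. Piperidine atoms are primed, and C2' is the stereocentre on C6.
- Retrosynthetic cuts, in order: first the O–benzyl bond on 7-O. Then C4a–C4, C4–C3 and O1–C2, which strips ring C back to an iodophenol (I on C4a, OH on C8a), CO and phenylacetylene. Then N1'–CH3, N1'–C6' and C2'–C3', which takes the piperidine back to a formyl group on C6.
- Enabling feature: the pyranone ring (O1, C2, C3, C4) is held to ring A only through C8a–O1 and C4a–C4, and C4a lies between C8a–O and C5–O. One iodine on C4a beside a single free C8a–OH therefore defines the annulation site.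
- Placing the iodine: it goes in while C5–O is still a free, formyl-chelated phenol that directs ortho to itself. Methylating C5–OH afterwards leaves 5-OMe, 7-OBn and 8a-OMOM all different.
- Forward order: ring A is bought as phloroglucinaldehyde and dressed (steps 1–4). The piperidine ring closes second (steps 5–9), the pyranone ring third (step 10), and 7-OH is freed last (step 11).
- Stereochemistry: C2' (S) is the only centre. (R)-tert-Butanesulfinamide sets it in a magnesium-chelated Grignard addition to the aldimine, and it is a spectator afterwards.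

Key step: step 10

Remark: the 7-oxygen travels as a benzyl ether and not as a second methyl ether, because dealkylating agents cannot be trusted to prefer 7-OMe over the chelating, out-of-plane 5-OMe of a 5,7-dimethoxyflavone, and hot nucleophilic media would put C2' at risk.

**Route**

Step 1
Reactants: 1 2,4,6-trihydroxybenzaldehyde
Product: 2 2,6-dihydroxy-4-(methoxymethoxy)benzaldehyde
Conditions: MOMCl (1.0 equiv), K2CO3 (1.0 equiv), acetone, 0 °C → rt
Reagents that add atoms: chloromethyl methyl ether, COCCl
Why: Williamson-type O-alkylation: the C8a–OH, para to the formyl group, is the most acidic hydroxyl and the only one that cannot hydrogen-bond to C=O, so one equivalent of the chloromethyl ether should be consumed there first.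

Step 2
Reactants: 2 2,6-dihydroxy-4-(methoxymethoxy)benzaldehyde
Product: 3 2-(benzyloxy)-6-hydroxy-4-(methoxymethoxy)benzaldehyde
Conditions: BnBr (1.05 equiv), K2CO3, DMF, rt
Reagents that add atoms: benzyl bromide, BrCc1ccccc1
Why: Williamson etherification of one of two equivalent ortho hydroxyls; the survivor (C5–OH) is held in the six-membered hydrogen-bond chelate with the formyl oxygen and should resist a second alkylation at room temperature.

Step 3
Reactants: 3 2-(benzyloxy)-6-hydroxy-4-(methoxymethoxy)benzaldehyde
Product: 4 6-(benzyloxy)-2-hydroxy-3-iodo-4-(methoxymethoxy)benzaldehyde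
Conditions: NIS (1.0 equiv), DMF, 0 °C → rt, dark
Reagents that add atoms: N-iodosuccinimide, O=C1CCC(=O)N1I
Why: Electrophilic aromatic iodination steered by the free phenol: C4a is ortho to C5–OH and flanked by a small OH, whereas C8 sits between two alkoxy groups, which is the ortho preference known for 2-hydroxy-4,6-dialkoxyaryl carbonyl compounds.

Step 4
Reactants: 4 6-(benzyloxy)-2-hydroxy-3-iodo-4-(methoxymethoxy)benzaldehyde
Product: 5 6-(benzyloxy)-3-iodo-2-methoxy-4-(methoxymethoxy)benzaldehyde
Conditions: MeI, K2CO3, DMF, 40 °C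
Reagents that add atoms: methyl iodide, CI
Why: Williamson methylation: carbonate in DMF breaks the chelate by deprotonation, and methyl iodide is small enough to reach the phenoxide between the formyl group and iodine.

Step 5
Reactants: 5 6-(benzyloxy)-3-iodo-2-methoxy-4-(methoxymethoxy)benzaldehyde, 6 (R)-tert-butanesulfinamide
Product: 7 (R_S,E)-N-[6-(benzyloxy)-3-iodo-2-methoxy-4-(methoxymethoxy)benzylidene]-2-methylpropane-2-sulfinamide
Conditions: Ti(OEt)4, THF, 65 °C
Reagents that add atoms: none
Why: Titanium(IV)-mediated condensation of an aldehyde with a sulfinamide, in which Ti(OEt)4 serves as Lewis acid and water scavenger; only the E-aldimine is expected and sulfur keeps its configuration.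

Step 6
Reactants: 7 (R_S,E)-N-[6-(benzyloxy)-3-iodo-2-methoxy-4-(methoxymethoxy)benzylidene]-2-methylpropane-2-sulfinamide, 8 1-bromo-4-chlorobutane
Product: 10 (R_S)-N-{(1S)-1-[6-(benzyloxy)-3-iodo-2-methoxy-4-(methoxymethoxy)phenyl]-5-chloropentyl}-2-methylpropane-2-sulfinamide, via 4-chlorobutylmagnesium bromide 9 (not isolated)
Conditions: 8, Mg, THF, rt; then 7, CH2Cl2, −78 → −40 °C; sat. aq NH4Cl
Reagents that add atoms: none
Why: Grignard 1,2-addition to an N-tert-butanesulfinyl aldimine through a chair-like six-membered transition state (Zimmerman–Traxler type) in which magnesium binds the sulfinyl oxygen and tert-butyl lies equatorial, so the alkyl group reaches the Si face of the (R_S)-imine and sets C2' as S; in a weakly coordinating solvent at low temperature addition should outrun iodine–magnesium exchange, and the minor diastereomer is removed by chromatography.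

Step 7
Reactants: 10 (R_S)-N-{(1S)-1-[6-(benzyloxy)-3-iodo-2-methoxy-4-(methoxymethoxy)phenyl]-5-chloropentyl}-2-methylpropane-2-sulfinamide
Product: 11 (2S)-2-[6-(benzyloxy)-3-iodo-2-methoxy-4-(methoxymethoxy)phenyl]-1-[(R)-tert-butylsulfinyl]piperidine
Conditions: KOt-Bu, THF, 0 °C → rt
Reagents that add atoms: none
Why: Intramolecular SN2 N-alkylation (6-exo-tet) of the sulfinamide anion on the primary chloride closes the piperidine ring (N1'–C6') without involving C2'.

Step 8
Reactants: 11 (2S)-2-[6-(benzyloxy)-3-iodo-2-methoxy-4-(methoxymethoxy)phenyl]-1-[(R)-tert-butylsulfinyl]piperidine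
Product: 12 5-(benzyloxy)-2-iodo-3-methoxy-4-[(2S)-piperidin-2-yl]phenol
Conditions: 4 M HCl in dioxane, MeOH, rt → 40 °C; then aq NaHCO3
Reagents that add atoms: none
Why: Acid methanolysis cleaves the N–S bond and the MOM acetal in one operation, while the benzyl ether, the methyl ether and the aryl iodide are inert to HCl at this temperature.

Step 9
Reactants: 12 5-(benzyloxy)-2-iodo-3-methoxy-4-[(2S)-piperidin-2-yl]phenol
Product: 13 5-(benzyloxy)-2-iodo-3-methoxy-4-[(2S)-1-methylpiperidin-2-yl]phenol
Conditions: 37% aq HCHO, NaBH(OAc)3, ClCH2CH2Cl, rt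
Reagents that add atoms: formaldehyde, C=O
Why: Reductive amination: formaldehyde forms the iminium ion at N1' and triacetoxyborohydride reduces it faster than formaldehyde can attack the phenol ring, with no alkylating agent present that could quaternise nitrogen or etherify C8a–OH.

Step 10
Reactants: 13 5-(benzyloxy)-2-iodo-3-methoxy-4-[(2S)-1-methylpiperidin-2-yl]phenol, 14 phenylacetylene, 15 carbon monoxide
Product: 18 7-(benzyloxy)-5-methoxy-6-[(2S)-1-methylpiperidin-2-yl]-2-phenyl-4H-chromen-4-one, via ortho-hydroxyaryl ynone 16 (not isolated), via beta-diethylaminoenone 17 (not isolated)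
Conditions: PdCl2(dppf) (5 mol %), CO (5 bar), Et2NH–DMF, 60 °C
Reagents that add atoms: none
Why: Pd(0) inserts into the C4a–I bond of 13, CO migrates in to give the aroylpalladium species (C4a–C4), and amine-assisted transfer of the acetylide of 14 followed by reductive elimination forms C4–C3 and releases ynone 16. Diethylamine then adds to the ynone in conjugate fashion to give β-aminoenone 17, the C8a–OH attacks C2 of this vinylogous amide, and loss of diethylamine forms O1–C2. The closest known reaction type is the palladium-catalysed carbonylative Sonogashira annulation of ortho-iodophenols with terminal alkynes to flavones, applied here to a more crowded iodide. The single ring that closes, the pyranone, does so in the 6-endo mode (addition–elimination on 17), and this amine relay withholds the ynone from the 5-exo-dig closure that leads to aurones. No stereocentre is created; C2' is a spectator, and the weakly basic medium and moderate temperature are chosen so that phenoxide-driven ionisation of the para benzylic C2'–N1' bond stays slow until O1 is tied into the ring. The step needs site selectivity, secured because iodine sits on C4a and C8a–OH is the only free hydroxyl (7-O is benzylated, 5-O methylated), and it needs CO uptake to beat direct alkynylation, which the copper-free catalyst, the CO pressure and the electron-rich arylpalladium favour.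

Step 11
Reactants: 18 7-(benzyloxy)-5-methoxy-6-[(2S)-1-methylpiperidin-2-yl]-2-phenyl-4H-chromen-4-one
Product: 19 7-hydroxy-5-methoxy-6-[(2S)-1-methylpiperidin-2-yl]-2-phenyl-4H-chromen-4-one
Conditions: H2 (1 atm), 10% Pd/C, EtOAc–MeOH, rt
Reagents that add atoms: none
Why: Catalytic hydrogenolysis of an aryl benzyl ether, which should be cleaved before the hindered, doubly ortho-substituted benzylic C2'–N1' bond or the conjugated C2=C3 bond is attacked, provided hydrogen uptake is stopped at one equivalent.

**Compound list**

1 | 2,4,6-trihydroxybenzaldehyde | O=Cc1c(O)cc(O)cc1O | starting material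
2 | 2,6-dihydroxy-4-(methoxymethoxy)benzaldehyde | O=Cc1c(O)cc(OCOC)cc1O | intermediate
3 | 2-(benzyloxy)-6-hydroxy-4-(methoxymethoxy)benzaldehyde | O=Cc1c(O)cc(OCOC)cc1OCc2ccccc2 | intermediate
4 | 6-(benzyloxy)-2-hydroxy-3-iodo-4-(methoxymethoxy)benzaldehyde | O=Cc1c(O)c(I)c(OCOC)cc1OCc2ccccc2 | intermediate
5 | 6-(benzyloxy)-3-iodo-2-methoxy-4-(methoxymethoxy)benzaldehyde | O=Cc1c(OC)c(I)c(OCOC)cc1OCc2ccccc2 | intermediate
6 | (R)-tert-butanesulfinamide | CC(C)(C)[S@@](=O)N | starting material
7 | (R_S,E)-N-[6-(benzyloxy)-3-iodo-2-methoxy-4-(methoxymethoxy)benzylidene]-2-methylpropane-2-sulfinamide | CC(C)(C)[S@@](=O)/N=C/c1c(OC)c(I)c(OCOC)cc1OCc2ccccc2 | intermediate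
8 | 1-bromo-4-chlorobutane | ClCCCCBr | starting material
9 | 4-chlorobutylmagnesium bromide | ClCCCC[Mg]Br | intermediate
10 | (R_S)-N-{(1S)-1-[6-(benzyloxy)-3-iodo-2-methoxy-4-(methoxymethoxy)phenyl]-5-chloropentyl}-2-methylpropane-2-sulfinamide | CC(C)(C)[S@@](=O)N[C@@H](CCCCCl)c1c(OC)c(I)c(OCOC)cc1OCc2ccccc2 | intermediate
11 | (2S)-2-[6-(benzyloxy)-3-iodo-2-methoxy-4-(methoxymethoxy)phenyl]-1-[(R)-tert-butylsulfinyl]piperidine | CC(C)(C)[S@@](=O)N1CCCC[C@H]1c2c(OC)c(I)c(OCOC)cc2OCc3ccccc3 | intermediate
12 | 5-(benzyloxy)-2-iodo-3-methoxy-4-[(2S)-piperidin-2-yl]phenol | COc1c(I)c(O)cc(OCc2ccccc2)c1[C@@H]3CCCCN3 | intermediate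
13 | 5-(benzyloxy)-2-iodo-3-methoxy-4-[(2S)-1-methylpiperidin-2-yl]phenol | COc1c(I)c(O)cc(OCc2ccccc2)c1[C@@H]3CCCCN3C | intermediate
14 | phenylacetylene | C#Cc1ccccc1 | starting material
15 | carbon monoxide | [C-]#[O+] | starting material
16 | 1-{4-(benzyloxy)-6-hydroxy-2-methoxy-3-[(2S)-1-methylpiperidin-2-yl]phenyl}-3-phenylprop-2-yn-1-one | COc1c(C(=O)C#Cc4ccccc4)c(O)cc(OCc2ccccc2)c1[C@@H]3CCCCN3C | intermediate
17 | 1-{4-(benzyloxy)-6-hydroxy-2-methoxy-3-[(2S)-1-methylpiperidin-2-yl]phenyl}-3-(diethylamino)-3-phenylprop-2-en-1-one (alkene geometry not defined) | COc1c(C(=O)C=C(N(CC)CC)c4ccccc4)c(O)cc(OCc2ccccc2)c1[C@@H]3CCCCN3C | intermediate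
18 | 7-(benzyloxy)-5-methoxy-6-[(2S)-1-methylpiperidin-2-yl]-2-phenyl-4H-chromen-4-one | COc1c([C@@H]2CCCCN2C)c(OCc4ccccc4)cc2oc(-c3ccccc3)cc(=O)c12 | intermediate
19 | 7-hydroxy-5-methoxy-6-[(2S)-1-methylpiperidin-2-yl]-2-phenyl-4H-chromen-4-one | COc1c([C@@H]2CCCCN2C)c(O)cc2oc(-c3ccccc3)cc(=O)c12 | target

Total step count: 11. Longest linear sequence: 11 steps (1 → 19).

**Steps most likely to fail**

Step 10.
- What may go wrong: oxidative addition may be sluggish at a C–I bond flanked by OH and OMe on an electron-rich ring. Diethylamine may capture the acylpalladium species. Alkynylation may occur without CO uptake. The configuration at C2' may erode through reversible C2'–N1' ionisation.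
- Fallback: build the same ynone without palladium or CO, setting out from 13.
  - Silylating the phenol (TBSCl, imidazole, DMF) should give the tert-butyldimethylsilyl ether F1.
  - Iodine–magnesium exchange with i-PrMgCl·LiCl in THF should give the arylmagnesium chloride F2.
  - Acylation with N-methoxy-N-methyl-3-phenylpropiolamide (Weinreb ketone synthesis) should give the silyl-protected ynone F3.
  - Fluoride (TBAF) in the presence of diethylamine frees the phenol. The sequence thereby rejoins the route at 16, which passes through 17 to 18.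

Step 6.
- What may go wrong: iodine–magnesium exchange at the dialkoxy-flanked iodide may compete with addition to a crowded aldimine. Facial selectivity may be poor if magnesium binds an ortho alkoxy oxygen instead of the sulfinyl oxygen.
- Fallback: replace the Grignard reagent with an organometallic that ignores aryl iodides, and close the ring by metathesis, setting out from 7.
  - Indium-mediated Barbier allylation with allyl bromide should attack the same Si face of the (R_S)-imine and give the homoallylic sulfinamide F4.
  - N-Allylation (NaH, allyl bromide, DMF) should give the N-allyl diene F5.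
  - Ring-closing metathesis with a second-generation ruthenium catalyst should give the N-sulfinyl tetrahydropyridine F6.
  - Diimide reduction (2-nitrobenzenesulfonylhydrazide, Et3N) spares the C–I and O-benzyl bonds and returns to the route at 11.

Step 3.
- What may go wrong: iodine may enter para to the phenol at C8, or a second iodination may occur.
- Fallback: reverse the order of iodination and benzylation, setting out from 2, in which C4a and C8 are equivalent by symmetry.
  - Mono-iodination (NIS, 1.0 equiv) therefore cannot give regioisomers and should lead to the symmetric-ring mono-iodide F7.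
  - Benzylation (BnBr, K2CO3) should then take the unhindered hydroxyl beside C8–H, because the hydroxyl wedged between the formyl group and iodine stays chelated and shielded. This returns to the route at 4.

**Further compounds**

F1 | step 10 | (2S)-2-[6-(benzyloxy)-4-(tert-butyldimethylsilyloxy)-3-iodo-2-methoxyphenyl]-1-methylpiperidine | COc1c(I)c(O[Si](C)(C)C(C)(C)C)cc(OCc2ccccc2)c1[C@@H]3CCCCN3C
F2 | step 10 | {4-(benzyloxy)-6-(tert-butyldimethylsilyloxy)-2-methoxy-3-[(2S)-1-methylpiperidin-2-yl]phenyl}magnesium chloride | COc1c([Mg]Cl)c(O[Si](C)(C)C(C)(C)C)cc(OCc2ccccc2)c1[C@@H]3CCCCN3C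
F3 | step 10 | 1-{4-(benzyloxy)-6-(tert-butyldimethylsilyloxy)-2-methoxy-3-[(2S)-1-methylpiperidin-2-yl]phenyl}-3-phenylprop-2-yn-1-one | COc1c(C(=O)C#Cc4ccccc4)c(O[Si](C)(C)C(C)(C)C)cc(OCc2ccccc2)c1[C@@H]3CCCCN3C
F4 | step 6 | (R_S)-N-{(1S)-1-[6-(benzyloxy)-3-iodo-2-methoxy-4-(methoxymethoxy)phenyl]but-3-enyl}-2-methylpropane-2-sulfinamide | CC(C)(C)[S@@](=O)N[C@@H](CC=C)c1c(OC)c(I)c(OCOC)cc1OCc2ccccc2
F5 | step 6 | (R_S)-N-allyl-N-{(1S)-1-[6-(benzyloxy)-3-iodo-2-methoxy-4-(methoxymethoxy)phenyl]but-3-enyl}-2-methylpropane-2-sulfinamide | CC(C)(C)[S@@](=O)N(CC=C)[C@@H](CC=C)c1c(OC)c(I)c(OCOC)cc1OCc2ccccc2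
F6 | step 6 | (2S)-2-[6-(benzyloxy)-3-iodo-2-methoxy-4-(methoxymethoxy)phenyl]-1-[(R)-tert-butylsulfinyl]-1,2,3,6-tetrahydropyridine | CC(C)(C)[S@@](=O)N1CC=CC[C@H]1c2c(OC)c(I)c(OCOC)cc2OCc3ccccc3
F7 | step 3 | 2,6-dihydroxy-3-iodo-4-(methoxymethoxy)benzaldehyde | O=Cc1c(O)c(I)c(OCOC)cc1O
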